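The route rests on disconnecting N1–C2 of the pyrrole ring. The feature exploited is that C2 bears bromine and is bonded directly to N1. A 2,2-dibromoethenyl group on the benzene carbon that becomes C3a already holds C3, C2 and the C2 bromine. Ring closure at nitrogen with loss of the other vinylic bromine therefore builds the 2-bromopyrrole ring in one metal-free operation, leaving the aryl bromides at C4, C5 and C6 alone. The precursor is N-[3,4,5-tribromo-2-(2,2-dibromoethenyl)phenyl]methanesulfonamide, assembled from 3-methyl-4-nitroaniline. After cyclisation the mesyl group is removed and C3 is methylsulfenylated.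

Key step: step 7

Step 1
Reactants: 1 3-methyl-4-nitroaniline
Product: 2 2,6-dibromo-3-methyl-4-nitroaniline
Conditions: Br2 (2.2 equiv), AcOH, 20 → 50 °C
Reagents that add atoms: bromine, BrBr
Why: Electrophilic aromatic bromination in which the amino group directs to its two ortho carbons (its para position is blocked by the nitro group, which is meta to both sites), so substitution should stop cleanly at the 2,6-dibromide.

Step 2
Reactants: 2 2,6-dibromo-3-methyl-4-nitroaniline
Product: 4 1,2,3-tribromo-4-methyl-5-nitrobenzene, via arenediazonium bromide 3 (not isolated)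
Conditions: t-BuONO, CuBr2, MeCN, 0 → 60 °C
Reagents that add atoms: CuBr2, [Cu+2].[Br-].[Br-] (the new bromine of 4); tert-butyl nitrite, CC(C)(C)ON=O (terminal nitrogen of intermediate 3 only)
Why: Non-aqueous Sandmeyer bromination, in which the alkyl nitrite diazotises the weakly basic, di-ortho-substituted nitroaniline and the aryl radical formed on loss of N2 takes bromine from CuBr2, a variant suited to anilines that resist aqueous diazotisation.

Step 3
Reactants: 4 1,2,3-tribromo-4-methyl-5-nitrobenzene
Product: 6 2,3,4-tribromo-6-nitrobenzaldehyde, via enamine 5 (not isolated)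
Conditions: Me2NCH(OMe)2, DMF, 115 °C; then NaIO4, DMF/H2O, 0 °C → rt
Reagents that add atoms: NaIO4, [Na+].[O-]I(=O)(=O)=O (aldehyde oxygen of 6); N,N-dimethylformamide dimethyl acetal, COC(OC)N(C)C (CH–NMe2 unit of intermediate 5 only)
Why: The methyl group ortho to nitro, further acidified by three bromines, condenses with the formamide acetal as in the first stage of a Leimgruber–Batcho synthesis, and periodate cleaves the electron-rich enamine C=C to the aldehyde; no secondary amine additive is used, which spares the bromine para to the nitro group from nucleophilic aromatic substitution.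

Step 4
Reactants: 6 2,3,4-tribromo-6-nitrobenzaldehyde; 7 carbon tetrabromide
Product: 8 1,2,3-tribromo-4-(2,2-dibromoethenyl)-5-nitrobenzene
Conditions: CBr4, PPh3, CH2Cl2, 0 °C
Reagents that add atoms: carbon tetrabromide, BrC(Br)(Br)Br
Why: Ramirez dibromo-olefination (first stage of the Corey–Fuchs sequence), a Wittig reaction of the ylide Ph3P=CBr2 made in the flask, which is routine for ortho-nitrobenzaldehydes and leaves nitro and aryl bromide groups untouched at 0 °C.

Step 5
Reactants: 8 1,2,3-tribromo-4-(2,2-dibromoethenyl)-5-nitrobenzene
Product: 9 3,4,5-tribromo-2-(2,2-dibromoethenyl)aniline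
Conditions: SnCl2·2H2O, EtOH, 75 °C
Reagents that add atoms: none
Why: Chemoselective nitro reduction by divalent tin, an electron-transfer process that does not hydrogenolyse vinylic or aryl C–Br bonds and is the standard way to ortho-(gem-dibromovinyl)anilines.

Step 6
Reactants: 9 3,4,5-tribromo-2-(2,2-dibromoethenyl)aniline; 10 methanesulfonyl chloride
Product: 11 N-[3,4,5-tribromo-2-(2,2-dibromoethenyl)phenyl]methanesulfonamide
Conditions: MsCl, pyridine, CH2Cl2, 0 °C → rt
Reagents that add atoms: methanesulfonyl chloride, CS(=O)(=O)Cl
Why: N-Sulfonylation of the primary aniline with pyridine as acid scavenger, where the weakly nucleophilic, ortho-substituted nitrogen should react only once and the dibromoalkene is inert.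

Step 7
Reactants: 11 N-[3,4,5-tribromo-2-(2,2-dibromoethenyl)phenyl]methanesulfonamide
Product: 13 2,4,5,6-tetrabromo-1-(methylsulfonyl)-1H-indole, via bromoalkyne 12 (not isolated)
Conditions: Cs2CO3, THF, 65 °C
Reagents that add atoms: none
Why: Cs2CO3 deprotonates the acidic sulfonamide N–H and removes HBr from the dibromoethenyl group by anti-elimination to give bromoalkyne 12; the sulfonamide nitrogen then adds to the bromine-bearing alkyne carbon and the C3 vinyl anion is protonated by CsHCO3, so N1–C2 forms and one bromine stays on C2. The closest known reaction type is the metal-free, base-mediated conversion of ortho-(gem-dibromovinyl) N-sulfonylanilines into N-sulfonyl-2-bromoindoles. The pyrrole ring closes in a 5-endo-dig mode, the only one the ortho tether allows, since attack at the aryl-bound alkyne carbon would give a four-membered ring. No stereocentre is created. The step needs chemoselectivity for loss of one vinylic bromine only; this is secured by the absence of any transition metal or strong external nucleophile, so the aryl C–Br bonds at C4, C5 and C6 and the new C2–Br bond do not react.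

Step 8
Reactants: 13 2,4,5,6-tetrabromo-1-(methylsulfonyl)-1H-indole
Product: 14 2,4,5,6-tetrabromo-1H-indole
Conditions: Bu4NF, THF, 60 °C; then aq. NH4Cl
Reagents that add atoms: none
Why: Fluoride-mediated N-desulfonylation of an N-sulfonylindole, in which fluoride attacks sulfur and expels an indolide made a good leaving group by four bromines, with no reductant or metal present to touch the C–Br bonds.

Step 9
Reactants: 14 2,4,5,6-tetrabromo-1H-indole
Product: 15 2,4,5,6-tetrabromo-3-(methylsulfanyl)-1H-indole
Conditions: MeSSMe, SO2Cl2, CH2Cl2, −20 °C; then 14, 0 °C → rt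
Reagents that add atoms: methanesulfenyl chloride, CSCl, made in the flask from dimethyl disulfide, CSSC, and sulfuryl chloride, O=S(=O)(Cl)Cl
Why: Electrophilic aromatic sulfenylation at C3, the only free and most nucleophilic position of the pyrrole ring of the N–H indole; C2 is blocked by bromine, so neither 2-sulfenylation nor sulfur migration can occur, and the small, reactive sulfenyl chloride should tolerate the peri bromine at C4.

Compound list
1 | 3-methyl-4-nitroaniline | Cc1cc(N)ccc1[N+](=O)[O-] | starting material
2 | 2,6-dibromo-3-methyl-4-nitroaniline | Cc1c(Br)c(N)c(Br)cc1[N+](=O)[O-] | intermediate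
3 | 2,6-dibromo-3-methyl-4-nitrobenzenediazonium bromide | Cc1c(Br)c([N+]#N)c(Br)cc1[N+](=O)[O-].[Br-] | intermediate (not isolated)
4 | 1,2,3-tribromo-4-methyl-5-nitrobenzene | Cc1c(Br)c(Br)c(Br)cc1[N+](=O)[O-] | intermediate
5 | (E)-N,N-dimethyl-2-(2,3,4-tribromo-6-nitrophenyl)ethen-1-amine | CN(C)/C=C/c1c(Br)c(Br)c(Br)cc1[N+](=O)[O-] | intermediate (not isolated)
6 | 2,3,4-tribromo-6-nitrobenzaldehyde | O=Cc1c(Br)c(Br)c(Br)cc1[N+](=O)[O-] | intermediate
7 | carbon tetrabromide | BrC(Br)(Br)Br | starting material
8 | 1,2,3-tribromo-4-(2,2-dibromoethenyl)-5-nitrobenzene | BrC(Br)=Cc1c(Br)c(Br)c(Br)cc1[N+](=O)[O-] | intermediate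
9 | 3,4,5-tribromo-2-(2,2-dibromoethenyl)aniline | Nc1cc(Br)c(Br)c(Br)c1C=C(Br)Br | intermediate
10 | methanesulfonyl chloride | CS(=O)(=O)Cl | starting material
11 | N-[3,4,5-tribromo-2-(2,2-dibromoethenyl)phenyl]methanesulfonamide | CS(=O)(=O)Nc1cc(Br)c(Br)c(Br)c1C=C(Br)Br | intermediate
12 | N-[3,4,5-tribromo-2-(bromoethynyl)phenyl]methanesulfonamide (present as its caesium salt) | CS(=O)(=O)Nc1cc(Br)c(Br)c(Br)c1C#CBr | intermediate (not isolated)
13 | 2,4,5,6-tetrabromo-1-(methylsulfonyl)-1H-indole | CS(=O)(=O)n1c(Br)cc2c(Br)c(Br)c(Br)cc21 | intermediate
14 | 2,4,5,6-tetrabromo-1H-indole | Brc1cc2c(Br)c(Br)c(Br)cc2[nH]1 | intermediate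
15 | 2,4,5,6-tetrabromo-3-(methylsulfanyl)-1H-indole | CSc1c(Br)[nH]c2cc(Br)c(Br)c(Br)c12 | target

Total step count: 9 (step 3 is a one-flask, two-stage operation).
Longest linear sequence: 9 steps, from 1 to 15.

Steps most likely to fail

1. Step 7 (key step). The elimination may stop at the bromoalkyne, the bromoalkyne may oligomerise faster than nitrogen attacks it, or the sulfonyl group may be lost before ring closure. Fallback: the C2 bromine is introduced by electrophilic bromination after a Leimgruber–Batcho ring closure. The route is left at compound 4. The crude enamine 5 is reduced with iron powder in AcOH at 80 °C, which should close the ring to 4,5,6-tribromo-1H-indole F1. Methanesulfenyl chloride in CH2Cl2 at 0 °C should then give 4,5,6-tribromo-3-(methylsulfanyl)-1H-indole F2. NBS in CH2Cl2 at 0 °C should brominate C2, the only free pyrrole position, and the route is rejoined at target 15.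

2. Step 3. Condensation at the methyl group, which is flanked by nitro and bromine, may be incomplete. Prolonged heating may also allow displacement of the bromine para to the nitro group by dimethylamine or methoxide. Fallback: the methyl group is oxidised through a benzylic halide. Setting out from compound 4, radical bromination with NBS and AIBN in PhCF3 at 85 °C should give 1,2,3-tribromo-4-(bromomethyl)-5-nitrobenzene F3. N-Methylmorpholine N-oxide in MeCN at rt should oxidise this to the aldehyde, rejoining the route at compound 6.

3. Step 9. Substitution at the deactivated, peri-hindered C3 may be sluggish, and the hydrogen chloride released may degrade the 2-bromoindole or promote ring chlorination. Fallback: the sulfenylation is run on the indolyl anion under acid-free conditions. Setting out from compound 14, MeMgBr (1.05 equiv) in THF at 0 °C should give bromo(2,4,5,6-tetrabromo-1H-indol-1-yl)magnesium F4. This is treated in the same flask with S-methyl methanethiosulfonate at 0 °C → rt, a C3 sulfenylation of an indolylmagnesium halide, and the route is rejoined at target 15.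

Further compounds
F1 | step 7 | 4,5,6-tribromo-1H-indole | Brc1cc2[nH]ccc2c(Br)c1Br
F2 | step 7 | 4,5,6-tribromo-3-(methylsulfanyl)-1H-indole | CSc1c[nH]c2cc(Br)c(Br)c(Br)c12
F3 | step 3 | 1,2,3-tribromo-4-(bromomethyl)-5-nitrobenzene | BrCc1c(Br)c(Br)c(Br)cc1[N+](=O)[O-]
F4 | step 9 | bromo(2,4,5,6-tetrabromo-1H-indol-1-yl)magnesium | Br[Mg]n1c(Br)cc2c(Br)c(Br)c(Br)cc21
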